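**Route outline**

- Retrosynthesis: the C7–C11 bond to the propanoate is cut first, then the C3 angelate ester, then C1–C10 (ring A), which uncovers a 4-methyl-4-alkylcyclohexa-2,5-dienone. Ring B is traced back through C9=C10 dehydrogenation and a Robinson annulation (C5–C10 and C6–C7) to an α-methyl aldehyde plus methyl vinyl ketone, and the C3–C4 bond to an allylboration.
- Enabling feature (eremophilane numbering): ring B (C5–C10) is a cyclohex-2-enone, C6=C7–C8(=O), whose quaternary C5 stands para to C8. It is therefore one half of a symmetric dienone in which C5 is only prochiral, and ring A (C1–C4) is a four-carbon tether from C5 to C10 that can close only cis.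
- Forward order: acyclic C1–C6 chain, then ring B (annulation, dehydrogenation), then ring A by radical cyclisation, then C7 iodination, O3 acylation and C7–C11 coupling.
- Stereochemistry: C3 and C4 come from a catalyst-controlled anti allylboration with the E-boronate. C5 and C10 arise in the key step, where the tether gives the cis fusion and the C3/C4 stereodiad picks the enone arm. C11 is set by a chiral nickel catalyst, and the Z-alkene of the angelate is bought with angelic acid.

Key step: step 12

Remarks: atoms are numbered as in eremophilane; TBS = tert-butyldimethylsilyl, PMB = 4-methoxybenzyl, Bpin = pinacolatoboryl. The (R)-enantiomer of the phosphoric acid TRIP is assumed to direct Re-face addition in step 3 (its antipode is used should the sense prove opposite). From step 5 until step 9, C5 is carried as a mixture of epimers, which step 9 erases.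

**Step 1**
Reactants: 1 (E)-2-methylbut-2-en-1-ol (tiglyl alcohol)
Product: 2 (E)-2-methylbut-2-en-1-yl acetate
Conditions: Ac2O, pyridine, DMAP (cat.), CH2Cl2, 0 °C to rt
Reagents that add atoms: acetic anhydride, CC(=O)OC(C)=O
Why: DMAP-catalysed acylation of a primary allylic alcohol is routine and does not touch the E-alkene.

**Step 2**
Reactants: 2 (E)-2-methylbut-2-en-1-yl acetate
Product: 3 4,4,5,5-tetramethyl-2-[(E)-2-methylbut-2-en-1-yl]-1,3,2-dioxaborolane
Conditions: Pd2(dba)3 (cat.), B2pin2, DMSO, 50 °C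
Reagents that add atoms: bis(pinacolato)diboron, CC1(C)OB(OC1(C)C)B1OC(C)(C)C(C)(C)O1
Why: Miyaura-type allylic borylation, in which zerovalent palladium ionises the acetate to the syn-1,2-dimethylallyl complex, acetate-assisted transmetalation with B2pin2 follows, and reductive elimination at the unsubstituted terminus should give the linear boronate with the E geometry kept under these mild, phosphine-free conditions.

**Step 3**
Reactants: 4 3-[(4-methoxybenzyl)oxy]propanal; 3 4,4,5,5-tetramethyl-2-[(E)-2-methylbut-2-en-1-yl]-1,3,2-dioxaborolane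
Product: 6 (3S,4R)-4,5-dimethyl-1-(PMB-oxy)hex-5-en-3-ol, via pinacol borate ester 5 (not isolated)
Conditions: (R)-TRIP (5 mol %), 4 Å MS, toluene, −30 °C; then H2O
Reagents that add atoms: none
Why: Chiral phosphoric acid-catalysed allylboration through a closed chair (Zimmerman–Traxler) transition state, in which the E geometry of the boronate places the γ-methyl equatorial and so gives the anti C3/C4 relationship, while the acid bound to a boronate oxygen selects the Re face of the aldehyde and sets 3S (hence 4R).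

**Step 4**
Reactants: 6 (3S,4R)-4,5-dimethyl-1-(PMB-oxy)hex-5-en-3-ol
Product: 7 (3S,4R)-4,5-dimethyl-1-(PMB-oxy)-3-(TBS-oxy)hex-5-ene
Conditions: TBSOTf, 2,6-lutidine, CH2Cl2, −78 to 0 °C
Reagents that add atoms: tert-butyldimethylsilyl triflate, CC(C)(C)[Si](C)(C)OS(=O)(=O)C(F)(F)F
Why: Silylation of a hindered secondary alcohol with the silyl triflate is reliable, and the bulky ether later serves as the conformational anchor of the key step.

**Step 5**
Reactants: 7 (3S,4R)-4,5-dimethyl-1-(PMB-oxy)-3-(TBS-oxy)hex-5-ene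
Product: 9 (2RS,3R,4S)-2,3-dimethyl-6-(PMB-oxy)-4-(TBS-oxy)hexan-1-ol, via B-alkyl-9-BBN adduct 8 (not isolated)
Conditions: 9-BBN, THF, 0 °C to rt; then NaOH, H2O2, H2O, 0 °C to rt
Reagents that add atoms: hydrogen peroxide, OO
Why: Anti-Markovnikov hydroboration of the 1,1-disubstituted alkene and oxidation with retention give the primary alcohol, and the new C5 centre forms without control because it is erased in step 9.

**Step 6**
Reactants: 9 (2RS,3R,4S)-2,3-dimethyl-6-(PMB-oxy)-4-(TBS-oxy)hexan-1-ol
Product: 10 (2RS,3R,4S)-2,3-dimethyl-6-(PMB-oxy)-4-(TBS-oxy)hexanal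
Conditions: TEMPO (cat.), PhI(OAc)2, CH2Cl2, rt
Reagents that add atoms: none
Why: Oxoammonium (TEMPO) oxidation stops at the aldehyde and tolerates silyl and PMB ethers, and epimerisation at the α-carbon is without consequence.

**Step 7**
Reactants: 10 (2RS,3R,4S)-2,3-dimethyl-6-(PMB-oxy)-4-(TBS-oxy)hexanal; 11 but-3-en-2-one (methyl vinyl ketone)
Product: 14 2-methyl-5-oxo-2-[(2R,3S)-5-(PMB-oxy)-3-(TBS-oxy)pentan-2-yl]hexanal (C2 epimers), via pyrrolidine enamine 12 (not isolated), via dihydropyran aminal 13 (not isolated)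
Conditions: pyrrolidine, 4 Å MS, toluene, rt; then 11, rt to 50 °C; then AcOH/NaOAc/H2O, rt
Reagents that add atoms: water, O
Why: Stork enamine Michael addition, in which the β-carbon of the trisubstituted enamine attacks methyl vinyl ketone to create quaternary C5 (the adduct rests as the cyclic aminal) and buffered hydrolysis releases the 1,5-keto aldehyde without harming the silyl or PMB ether.

**Step 8**
Reactants: 14 2-methyl-5-oxo-2-[(2R,3S)-5-(PMB-oxy)-3-(TBS-oxy)pentan-2-yl]hexanal
Product: 16 4-methyl-4-[(2R,3S)-5-(PMB-oxy)-3-(TBS-oxy)pentan-2-yl]cyclohex-2-en-1-one (C4 epimers), via aldol adduct 15 (not isolated)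
Conditions: KOH, MeOH–THF, 0 °C to rt
Reagents that add atoms: none
Why: Intramolecular aldol condensation (second half of the Robinson annulation), in which the methyl ketone enolate closes the six-membered ring on the non-enolisable aldehyde and base-promoted dehydration gives the conjugated 4,4-disubstituted cyclohexenone.

**Step 9**
Reactants: 16 4-methyl-4-[(2R,3S)-5-(PMB-oxy)-3-(TBS-oxy)pentan-2-yl]cyclohex-2-en-1-one
Product: 18 4-methyl-4-[(2R,3S)-5-(PMB-oxy)-3-(TBS-oxy)pentan-2-yl]cyclohexa-2,5-dien-1-one, via silyl dienol ether 17 (not isolated)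
Conditions: LiN(iPr)2, TMSCl, THF, −78 °C; then Pd(OAc)2 (1.1 equiv), MeCN, rt
Reagents that add atoms: none
Why: Saegusa–Ito dehydrogenation, in which deprotonation is possible only at C9, palladation of the cross-conjugated silyl dienol ether at C9 is followed by β-hydride elimination from C10, and both C5 epimers converge on one symmetric dienone.

**Step 10**
Reactants: 18 4-methyl-4-[(2R,3S)-5-(PMB-oxy)-3-(TBS-oxy)pentan-2-yl]cyclohexa-2,5-dien-1-one
Product: 19 4-[(2R,3S)-5-hydroxy-3-(TBS-oxy)pentan-2-yl]-4-methylcyclohexa-2,5-dien-1-one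
Conditions: DDQ, CH2Cl2–pH 7 buffer, 0 °C to rt
Reagents that add atoms: none
Why: Oxidative PMB cleavage (benzylic hydride abstraction by DDQ, then hydrolysis of the oxocarbenium ion) is selective for the electron-rich ether over the silyl ether and the electron-poor dienone.

**Step 11**
Reactants: 19 4-[(2R,3S)-5-hydroxy-3-(TBS-oxy)pentan-2-yl]-4-methylcyclohexa-2,5-dien-1-one
Product: 20 4-[(2R,3S)-5-iodo-3-(TBS-oxy)pentan-2-yl]-4-methylcyclohexa-2,5-dien-1-one
Conditions: I2, PPh3, imidazole, CH2Cl2, 0 °C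
Reagents that add atoms: iodine, II
Why: Appel-type iodination (alkoxyphosphonium formation, SN2 displacement at the primary carbon) runs under buffered neutral conditions that avoid an acid-induced dienone–phenol rearrangement.

**Step 12**
Reactants: 20 4-[(2R,3S)-5-iodo-3-(TBS-oxy)pentan-2-yl]-4-methylcyclohexa-2,5-dien-1-one
Product: 21 (4aR,5R,6S,8aR)-4a,5-dimethyl-6-(TBS-oxy)-4a,5,6,7,8,8a-hexahydronaphthalen-2(1H)-one
Conditions: Bu3SnH (slow addition), Et3B (cat.), air, toluene, −78 °C
Reagents that add atoms: none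
Why: Et3B/air generates a stannyl radical at −78 °C that abstracts iodine from C1; the nucleophilic primary radical adds to C10, the β-carbon of one enone arm, and the C9 α-keto radical so formed is reduced by Bu3SnH, which leaves the other arm as the C6=C7–C8 enone. The closest known reaction type is the reductive radical conjugate cyclisation of halide-tethered 4,4-disubstituted cyclohexa-2,5-dienones to cis-fused bicyclic enones. Ring A is closed by 6-exo-trig attack that forms the C1–C10 bond. C10 is fixed by the tether, which is anchored at C5 and can reach the dienone only from its own face, so the new C10–H lies cis to the C5 methyl; C5 becomes stereogenic through the choice of arm, which the C3/C4 stereodiad dictates via a chair-like transition state with equatorial OTBS, equatorial C5 methyl, axial spectator arm (C6) and an axial C4 methyl that meets only hydrogens. The step therefore needs only discrimination between the two diastereotopic arms, and the competing arm or chair would force a 1,3-diaxial contact (OTBS with C6, OTBS with the C5 methyl, or C4 methyl with C9), a penalty sharpened by the bulky silyl ether and the low temperature. Slow addition of the hydride keeps its concentration low so that cyclisation outruns direct reduction of the C1 radical.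

**Step 13**
Reactants: 21 (4aR,5R,6S,8aR)-4a,5-dimethyl-6-(TBS-oxy)-4a,5,6,7,8,8a-hexahydronaphthalen-2(1H)-one
Product: 22 (4aS,5R,6S,8aR)-3-iodo-4a,5-dimethyl-6-(TBS-oxy)-4a,5,6,7,8,8a-hexahydronaphthalen-2(1H)-one
Conditions: I2, pyridine, CH2Cl2, 0 °C to rt
Reagents that add atoms: iodine, II
Why: α-Iodination of the enone by a Baylis–Hillman-type addition–elimination (pyridine adds to C6, the enolate is iodinated at C7, pyridine leaves), a reaction established for 4,4-disubstituted cyclohexenones and possible only at C7 here.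

**Step 14**
Reactants: 22 (4aS,5R,6S,8aR)-3-iodo-4a,5-dimethyl-6-(TBS-oxy)-4a,5,6,7,8,8a-hexahydronaphthalen-2(1H)-one
Product: 23 (4aS,5R,6S,8aR)-6-hydroxy-3-iodo-4a,5-dimethyl-4a,5,6,7,8,8a-hexahydronaphthalen-2(1H)-one
Conditions: HF·pyridine, THF–pyridine, 0 °C to rt
Reagents that add atoms: none
Why: Fluoride-driven desilylation under non-basic conditions leaves the α-iodoenone and all stereocentres untouched.

**Step 15**
Reactants: 23 (4aS,5R,6S,8aR)-6-hydroxy-3-iodo-4a,5-dimethyl-4a,5,6,7,8,8a-hexahydronaphthalen-2(1H)-one; 24 angelic acid, (Z)-2-methylbut-2-enoic acid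
Product: 26 (1R,2S,4aR,8aS)-7-iodo-1,8a-dimethyl-6-oxo-1,2,3,4,4a,5,6,8a-octahydronaphthalen-2-yl (Z)-2-methylbut-2-enoate, via mixed anhydride 25 (not isolated)
Conditions: 24, 2,4,6-trichlorobenzoyl chloride, Et3N, toluene, rt; then 23, toluene, 75 °C
Reagents that add atoms: none
Why: Yamaguchi esterification, in which the alcohol attacks the less hindered angeloyl carbonyl of the mixed anhydride, and leaving out nucleophilic catalysts such as DMAP avoids the addition–elimination path that turns angelates into tiglates.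

**Step 16**
Reactants: 26 (1R,2S,4aR,8aS)-7-iodo-1,8a-dimethyl-6-oxo-1,2,3,4,4a,5,6,8a-octahydronaphthalen-2-yl (Z)-2-methylbut-2-enoate; 27 methyl 2-chloropropanoate (racemic)
Product: 28 methyl (2R)-2-[(4aR,7S,8R,8aR)-8,8a-dimethyl-7-{[(Z)-2-methylbut-2-enoyl]oxy}-3-oxo-3,4,4a,5,6,7,8,8a-octahydronaphthalen-2-yl]propanoate (target)
Conditions: NiBr2·diglyme (10 mol %), chiral 4-heptyl-BiOX bis-oxazoline ligand (enantiomer chosen for 11R), Mn powder, TMSCl (cat.), DMA–THF, 0 to 10 °C
Reagents that add atoms: none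
Why: Proposed new method: oxidative addition of ligated zerovalent nickel into the C7–I bond gives an alkenylnickel species, chloride abstraction from 27 produces a planar α-ester radical (erasing the configuration of the racemic chloride), radical capture leads to a trivalent nickel alkenyl–alkyl complex whose reductive elimination forges C7–C11 with the bis-oxazoline ligand rather than the distant ring stereocentres fixing 11R, and Mn closes the cycle under neutral conditions that spare C11–H and the angelate; the closest known reaction type is the nickel-catalysed enantioconvergent reductive cross-coupling of racemic α-chloro esters with aryl iodides (and of benzylic chlorides with alkenyl bromides), from which this step differs by the α-iodoenone partner.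

**Compound list**

1 | (E)-2-methylbut-2-en-1-ol (tiglyl alcohol) | C/C=C(\C)CO | starting material
2 | (E)-2-methylbut-2-en-1-yl acetate | C/C=C(\C)COC(C)=O | intermediate
3 | 4,4,5,5-tetramethyl-2-[(E)-2-methylbut-2-en-1-yl]-1,3,2-dioxaborolane | C/C=C(\C)CB1OC(C)(C)C(C)(C)O1 | intermediate
4 | 3-[(4-methoxybenzyl)oxy]propanal | COc1ccc(COCCC=O)cc1 | starting material
5 | pinacol borate ester of 6 (O-Bpin at C3, not isolated) | COc1ccc(COCC[C@H](OB2OC(C)(C)C(C)(C)O2)[C@H](C)C(C)=C)cc1 | intermediate
6 | (3S,4R)-4,5-dimethyl-1-(PMB-oxy)hex-5-en-3-ol | COc1ccc(COCC[C@H](O)[C@H](C)C(C)=C)cc1 | intermediate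
7 | (3S,4R)-4,5-dimethyl-1-(PMB-oxy)-3-(TBS-oxy)hex-5-ene | COc1ccc(COCC[C@H](O[Si](C)(C)C(C)(C)C)[C@H](C)C(C)=C)cc1 | intermediate
8 | 9-[(3R,4S)-2,3-dimethyl-6-(PMB-oxy)-4-(TBS-oxy)hexyl]-9-borabicyclo[3.3.1]nonane (C2 epimers, not isolated) | COc1ccc(COCC[C@H](O[Si](C)(C)C(C)(C)C)[C@H](C)C(C)CB2C3CCCC2CCC3)cc1 | intermediate
9 | (2RS,3R,4S)-2,3-dimethyl-6-(PMB-oxy)-4-(TBS-oxy)hexan-1-ol | COc1ccc(COCC[C@H](O[Si](C)(C)C(C)(C)C)[C@H](C)C(C)CO)cc1 | intermediate
10 | (2RS,3R,4S)-2,3-dimethyl-6-(PMB-oxy)-4-(TBS-oxy)hexanal | COc1ccc(COCC[C@H](O[Si](C)(C)C(C)(C)C)[C@H](C)C(C)C=O)cc1 | intermediate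
11 | but-3-en-2-one (methyl vinyl ketone) | CC(=O)C=C | starting material
12 | 1-[(3R,4S)-2,3-dimethyl-6-(PMB-oxy)-4-(TBS-oxy)hex-1-en-1-yl]pyrrolidine (E/Z mixture, not isolated) | COc1ccc(COCC[C@H](O[Si](C)(C)C(C)(C)C)[C@H](C)C(C)=CN2CCCC2)cc1 | intermediate
13 | 1-{3,6-dimethyl-3-[(2R,3S)-5-(PMB-oxy)-3-(TBS-oxy)pentan-2-yl]-3,4-dihydro-2H-pyran-2-yl}pyrrolidine (diastereomer mixture, not isolated) | COc1ccc(COCC[C@H](O[Si](C)(C)C(C)(C)C)[C@H](C)C2(C)CC=C(C)OC2N3CCCC3)cc1 | intermediate
14 | 2-methyl-5-oxo-2-[(2R,3S)-5-(PMB-oxy)-3-(TBS-oxy)pentan-2-yl]hexanal (C2 epimers) | COc1ccc(COCC[C@H](O[Si](C)(C)C(C)(C)C)[C@H](C)C(C)(C=O)CCC(C)=O)cc1 | intermediate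
15 | 3-hydroxy-4-methyl-4-[(2R,3S)-5-(PMB-oxy)-3-(TBS-oxy)pentan-2-yl]cyclohexan-1-one (diastereomer mixture, not isolated) | COc1ccc(COCC[C@H](O[Si](C)(C)C(C)(C)C)[C@H](C)C2(C)CCC(=O)CC2O)cc1 | intermediate
16 | 4-methyl-4-[(2R,3S)-5-(PMB-oxy)-3-(TBS-oxy)pentan-2-yl]cyclohex-2-en-1-one (C4 epimers) | COc1ccc(COCC[C@H](O[Si](C)(C)C(C)(C)C)[C@H](C)C2(C)CCC(=O)C=C2)cc1 | intermediate
17 | trimethyl({4-methyl-4-[(2R,3S)-5-(PMB-oxy)-3-(TBS-oxy)pentan-2-yl]cyclohexa-1,5-dien-1-yl}oxy)silane (C4 epimers, not isolated) | COc1ccc(COCC[C@H](O[Si](C)(C)C(C)(C)C)[C@H](C)C2(C)CC=C(O[Si](C)(C)C)C=C2)cc1 | intermediate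
18 | 4-methyl-4-[(2R,3S)-5-(PMB-oxy)-3-(TBS-oxy)pentan-2-yl]cyclohexa-2,5-dien-1-one | COc1ccc(COCC[C@H](O[Si](C)(C)C(C)(C)C)[C@H](C)C2(C)C=CC(=O)C=C2)cc1 | intermediate
19 | 4-[(2R,3S)-5-hydroxy-3-(TBS-oxy)pentan-2-yl]-4-methylcyclohexa-2,5-dien-1-one | CC(C)(C)[Si](C)(C)O[C@@H](CCO)[C@H](C)C1(C)C=CC(=O)C=C1 | intermediate
20 | 4-[(2R,3S)-5-iodo-3-(TBS-oxy)pentan-2-yl]-4-methylcyclohexa-2,5-dien-1-one | CC(C)(C)[Si](C)(C)O[C@@H](CCI)[C@H](C)C1(C)C=CC(=O)C=C1 | intermediate
21 | (4aR,5R,6S,8aR)-4a,5-dimethyl-6-(TBS-oxy)-4a,5,6,7,8,8a-hexahydronaphthalen-2(1H)-one (cis-fused; 3S,4R,5R,10R in eremophilane numbering) | CC(C)(C)[Si](C)(C)O[C@H]1CC[C@@H]2CC(=O)C=C[C@]2(C)[C@H]1C | intermediate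
22 | (4aS,5R,6S,8aR)-3-iodo-4a,5-dimethyl-6-(TBS-oxy)-4a,5,6,7,8,8a-hexahydronaphthalen-2(1H)-one | CC(C)(C)[Si](C)(C)O[C@H]1CC[C@@H]2CC(=O)C(I)=C[C@]2(C)[C@H]1C | intermediate
23 | (4aS,5R,6S,8aR)-6-hydroxy-3-iodo-4a,5-dimethyl-4a,5,6,7,8,8a-hexahydronaphthalen-2(1H)-one | O[C@H]1CC[C@@H]2CC(=O)C(I)=C[C@]2(C)[C@H]1C | intermediate
24 | angelic acid, (Z)-2-methylbut-2-enoic acid | C/C=C(/C)C(=O)O | starting material
25 | (Z)-2-methylbut-2-enoic 2,4,6-trichlorobenzoic anhydride (not isolated) | C/C=C(/C)C(=O)OC(=O)c1c(Cl)cc(Cl)cc1Cl | intermediate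
26 | (1R,2S,4aR,8aS)-7-iodo-1,8a-dimethyl-6-oxo-1,2,3,4,4a,5,6,8a-octahydronaphthalen-2-yl (Z)-2-methylbut-2-enoate | C/C=C(/C)C(=O)O[C@H]1CC[C@@H]2CC(=O)C(I)=C[C@]2(C)[C@H]1C | intermediate
27 | methyl 2-chloropropanoate (racemic) | CC(Cl)C(=O)OC | starting material
28 | methyl (2R)-2-[(4aR,7S,8R,8aR)-8,8a-dimethyl-7-{[(Z)-2-methylbut-2-enoyl]oxy}-3-oxo-3,4,4a,5,6,7,8,8a-octahydronaphthalen-2-yl]propanoate | C/C=C(/C)C(=O)O[C@H]1CC[C@@H]2CC(=O)C([C@@H](C)C(=O)OC)=C[C@]2(C)[C@H]1C | target

**Step count and risks**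

Total steps: 16. Longest linear sequence: 16 steps (1 to 28; compounds 4, 11, 24 and 27 are bought).

Steps most likely to fail:

Step 16 (new method). Three things may go wrong: the alkenylnickel intermediate may be protonated or reduced instead of coupling, the α-ester radical may add to the enone or the angelate, or the ligand may fail to override the substrate at C11. The fallback sets out from 26 and uses a palladium-catalysed Negishi-type coupling with the Reformatsky reagent bromo(1-methoxy-1-oxopropan-2-yl)zinc F1. F1 is made from methyl 2-bromopropanoate and Zn dust in THF and coupled with Pd(dba)2/P(tBu)3 at rt. Without asymmetric induction this should give 28 together with the 11-epimer of the target F2. The two are separated by preparative HPLC, and the route is rejoined at 28.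

Step 12. The two enone arms may be distinguished too weakly in the early, reactant-like radical transition state, or the C1 radical may be reduced before it cyclises. The fallback sets out from 20 and replaces kinetic by thermodynamic arm selection. Kornblum substitution with NaNO2 in DMF should give the nitroalkane 4-methyl-4-[(2R,3S)-5-nitro-3-(TBS-oxy)pentan-2-yl]cyclohexa-2,5-dien-1-one F3. Catalytic DBU in MeCN then triggers a reversible intramolecular nitronate Michael addition onto C10 (again 6-exo), so that the system can settle in the least strained cis-fused product, the 1-nitro derivative of 21 F4 (C1 epimers). Radical denitration (Bu3SnH, AIBN, toluene, reflux) returns the sequence to 21.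

Step 7. The Michael addition may stall at the hindered, β-branched enamine carbon while methyl vinyl ketone oligomerises. The fallback sets out from 10 and forms quaternary C5 by alkylation instead of conjugate addition. Condensation with cyclohexylamine gives the N-cyclohexyl imine of 10 F5. Deprotonation with LiN(iPr)2 in THF and alkylation of the metalloenamine with 2-(2-bromoethyl)-2-methyl-1,3-dioxolane give the alkylated imine F6. Aqueous oxalic acid hydrolyses the imine to the aldehyde ketal F7, and removal of the dioxolane (PPTS, acetone–water) brings the sequence back to 14.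

**Further compounds**

F1 | step 16 | bromo(1-methoxy-1-oxopropan-2-yl)zinc | COC(=O)C(C)[Zn]Br
F2 | step 16 | methyl (2S)-2-[(4aR,7S,8R,8aR)-8,8a-dimethyl-7-{[(Z)-2-methylbut-2-enoyl]oxy}-3-oxo-3,4,4a,5,6,7,8,8a-octahydronaphthalen-2-yl]propanoate (11-epimer of 28) | C/C=C(/C)C(=O)O[C@H]1CC[C@@H]2CC(=O)C([C@H](C)C(=O)OC)=C[C@]2(C)[C@H]1C
F3 | step 12 | 4-methyl-4-[(2R,3S)-5-nitro-3-(TBS-oxy)pentan-2-yl]cyclohexa-2,5-dien-1-one | CC(C)(C)[Si](C)(C)O[C@@H](CC[N+](=O)[O-])[C@H](C)C1(C)C=CC(=O)C=C1
F4 | step 12 | 4a,5-dimethyl-8-nitro-6-(TBS-oxy)-4a,5,6,7,8,8a-hexahydronaphthalen-2(1H)-one with the ring configuration of 21 (1-nitro derivative of 21, C1 epimers) | CC(C)(C)[Si](C)(C)O[C@H]1CC([N+](=O)[O-])[C@@H]2CC(=O)C=C[C@]2(C)[C@H]1C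
F5 | step 7 | N-cyclohexyl imine of 10 (C2 epimers) | COc1ccc(COCC[C@H](O[Si](C)(C)C(C)(C)C)[C@H](C)C(C)C=NC2CCCCC2)cc1
F6 | step 7 | N-cyclohexyl imine of 2-methyl-2-[2-(2-methyl-1,3-dioxolan-2-yl)ethyl]-substituted aldehyde (alkylated imine, C2 epimers) | COc1ccc(COCC[C@H](O[Si](C)(C)C(C)(C)C)[C@H](C)C(C)(CCC2(C)OCCO2)C=NC3CCCCC3)cc1
F7 | step 7 | 2-methyl-4-(2-methyl-1,3-dioxolan-2-yl)-2-[(2R,3S)-5-(PMB-oxy)-3-(TBS-oxy)pentan-2-yl]butanal (aldehyde ketal, C2 epimers) | COc1ccc(COCC[C@H](O[Si](C)(C)C(C)(C)C)[C@H](C)C(C)(CCC2(C)OCCO2)C=O)cc1
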